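**Strategy.** Target numbering: C1 is the methyl-bearing quaternary ring-fusion carbon, C2/C3 the ring CH2 pair, C4 the isopropyl carbinol, C5 the ring-fusion CH, C6 the veratroyloxy CH, C7 CH2, C8=C9 the alkene and C10 the angeloyloxy CH. The five-membered ring (C1–C5) is opened at C1–C5. The chain C9–C10–C1(CH3)–C2–C3–C4 is then (S)-citronellol, with its methine as C1. An α-diazo-β-keto ester (C4 ketone, C5 diazo carbon, C6 ester) closes the cyclopentanone by rhodium-carbenoid insertion into the tertiary C1–H bond, which creates the quaternary centre in one operation. C10 oxygenation, C5 equilibration, C6 methallylation, C4 isopropyl addition and ring-closing metathesis (C8=C9) complete the seven-membered ring.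

Key step: step 5

Remark: locants C1–C10 are the target numbering above and OTMP stands for (2,2,6,6-tetramethylpiperidin-1-yl)oxy. The β-keto ester 8 interconverts with its C5 epimer through the enol, so 9–13 are carried as mixtures at C5 until step 11 fixes this centre.

Step 1
Reactants: 1 (S)-citronellol
Product: 2 tert-butyl{[(3S)-3,7-dimethyloct-6-en-1-yl]oxy}dimethylsilane
Conditions: TBSCl, imidazole, DMF, 0 °C to rt
Reagents that add atoms: tert-butyldimethylsilyl chloride, CC(C)(C)[Si](C)(C)Cl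
Why: Silylation of the primary alcohol masks the C9 oxygen as an ether that should be inert to ozone, SnCl2, base and the rhodium carbenoid.

Step 2
Reactants: 2 tert-butyl{[(3S)-3,7-dimethyloct-6-en-1-yl]oxy}dimethylsilane
Product: 4 (4S)-6-[(tert-butyldimethylsilyl)oxy]-4-methylhexanal, via secondary ozonide 3 (not isolated)
Conditions: O3, CH2Cl2, −78 °C; then PPh3, −78 °C to rt
Reagents that add atoms: ozone, O=[O+][O-]
Why: Ozonolysis of the trisubstituted alkene with reductive work-up removes the isopropylidene end as acetone and should give the C4 aldehyde without touching the remote stereocentre.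

Step 3
Reactants: 4 (4S)-6-[(tert-butyldimethylsilyl)oxy]-4-methylhexanal; 5 methyl diazoacetate
Product: 6 methyl (6S)-8-[(tert-butyldimethylsilyl)oxy]-6-methyl-3-oxooctanoate
Conditions: SnCl2 (10 mol %), CH2Cl2, rt
Reagents that add atoms: none
Why: Roskamp homologation, in which the diazo ester adds to the tin-activated aldehyde and a 1,2-hydride shift with loss of N2 gives the β-keto ester (C4 ketone, C5 methylene, C6 ester).

Step 4
Reactants: 6 methyl (6S)-8-[(tert-butyldimethylsilyl)oxy]-6-methyl-3-oxooctanoate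
Product: 7 methyl (6S)-8-[(tert-butyldimethylsilyl)oxy]-2-diazo-6-methyl-3-oxooctanoate
Conditions: 4-acetamidobenzenesulfonyl azide, Et3N, MeCN, 0 °C to rt
Reagents that add atoms: 4-acetamidobenzenesulfonyl azide, CC(=O)Nc1ccc(cc1)S(=O)(=O)N=[N+]=[N-]
Why: Regitz diazo transfer to the active methylene of a β-keto ester installs the diazo group at C5.

Step 5
Reactants: 7 methyl (6S)-8-[(tert-butyldimethylsilyl)oxy]-2-diazo-6-methyl-3-oxooctanoate
Product: 8 methyl (1R,2R)-2-{2-[(tert-butyldimethylsilyl)oxy]ethyl}-2-methyl-5-oxocyclopentane-1-carboxylate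
Conditions: Rh2(OAc)4 (1 mol %), CH2Cl2, rt, slow addition of 7
Reagents that add atoms: none
Why: Rh2(OAc)4 expels N2 from 7 to give an electrophilic divalent-rhodium carbenoid at C5, which inserts into the C1–H bond through a concerted three-centre transition state and releases the catalyst. The closest known reaction type is the dirhodium-catalysed intramolecular 1,5 C–H insertion of α-diazo-β-keto esters to 2-alkoxycarbonylcyclopentanones. The ring C1–C2–C3–C4–C5 closes by 1,5-insertion, the carbenoid carbon and the C–H bond meeting in a six-centre chair-like array that is favoured over four- or six-membered alternatives. The quaternary C1 is controlled by the substrate: insertion proceeds with retention at the C–H carbon, so the (S) methine of citronellol becomes C1 with methyl, C2 and C10 placed as in the target, while C5 stays enolisable and is fixed in step 11. The step needs site selectivity, which the chain length secures because the tertiary, electron-rich C1–H is the only C–H bond in the 1,5-position and the silyloxy oxygen on C9 is too far away to deactivate it; slow addition at low concentration should suppress carbene dimerisation.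

Step 6
Reactants: 8 methyl (1R,2R)-2-{2-[(tert-butyldimethylsilyl)oxy]ethyl}-2-methyl-5-oxocyclopentane-1-carboxylate
Product: 9 methyl (7R)-7-{2-[(tert-butyldimethylsilyl)oxy]ethyl}-7-methyl-1,4-dioxaspiro[4.4]nonane-6-carboxylate (both epimers at target C5)
Conditions: (TMSOCH2)2, TMSOTf (5 mol %), CH2Cl2, −78 to −20 °C; pyridine quench
Reagents that add atoms: 1,2-bis(trimethylsilyloxy)ethane, C[Si](C)(C)OCCO[Si](C)(C)C
Why: Noyori ketalisation converts the C4 ketone into a dioxolane under aprotic low-temperature conditions that should spare the primary TBS ether, and it removes the β-dicarbonyl reactivity before the aldehyde chemistry at C9.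

Step 7
Reactants: 9 methyl (7R)-7-{2-[(tert-butyldimethylsilyl)oxy]ethyl}-7-methyl-1,4-dioxaspiro[4.4]nonane-6-carboxylate
Product: 10 methyl (7R)-7-(2-hydroxyethyl)-7-methyl-1,4-dioxaspiro[4.4]nonane-6-carboxylate (both epimers at target C5)
Conditions: HF·pyridine, pyridine, THF, 0 °C
Reagents that add atoms: none
Why: Buffered fluoride desilylation frees the primary C9 alcohol while the dioxolane and the hindered ester should stay intact; cold, brief treatment limits lactonisation.

Step 8
Reactants: 10 methyl (7R)-7-(2-hydroxyethyl)-7-methyl-1,4-dioxaspiro[4.4]nonane-6-carboxylate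
Product: 11 methyl (7R)-7-methyl-7-(2-oxoethyl)-1,4-dioxaspiro[4.4]nonane-6-carboxylate (both epimers at target C5)
Conditions: Dess–Martin periodinane, pyridine, CH2Cl2, 0 °C to rt
Reagents that add atoms: none
Why: Dess–Martin oxidation of the primary alcohol should give the C9 aldehyde under buffered conditions that do not harm the ketal.

Step 9
Reactants: 11 methyl (7R)-7-methyl-7-(2-oxoethyl)-1,4-dioxaspiro[4.4]nonane-6-carboxylate
Product: 12 methyl (7S)-7-methyl-7-[(1S)-2-oxo-1-OTMP-ethyl]-1,4-dioxaspiro[4.4]nonane-6-carboxylate (both epimers at target C5)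
Conditions: TEMPO (1.5 equiv), (5S)-5-benzyl-2,2,3-trimethylimidazolidin-4-one trifluoroacetate (20 mol %), CuCl2 (10 mol %), air, acetone, −20 °C
Reagents that add atoms: TEMPO, CC1(C)CCCC(C)(C)N1[O]
Why: Organocatalytic enamine α-oxyamination of an aldehyde with TEMPO, divalent copper and air, in which the benzyl group of the (5S)-catalyst is expected to shield the Re face of the (E)-enamine so that oxygen reaches the Si face of C10 (catalyst control, target 10R) and the alkoxyamine then serves as the C10–O protecting group.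

Step 10
Reactants: 12 methyl (7S)-7-methyl-7-[(1S)-2-oxo-1-OTMP-ethyl]-1,4-dioxaspiro[4.4]nonane-6-carboxylate
Product: 13 methyl (7S)-7-methyl-7-[(1R)-1-OTMP-prop-2-en-1-yl]-1,4-dioxaspiro[4.4]nonane-6-carboxylate (both epimers at target C5)
Conditions: Ph3PCH3Br, KN(SiMe3)2, THF, 0 °C; then 12, −78 to 0 °C
Reagents that add atoms: methyltriphenylphosphonium bromide, [Br-].C[P+](c1ccccc1)(c1ccccc1)c1ccccc1
Why: Wittig methylenation of the aldehyde should be fast at low temperature compared with enolisation of the hindered α-oxy carbon or attack on the ester, and gives the vinyl carbinol unit C10–C9.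

Step 11
Reactants: 13 methyl (7S)-7-methyl-7-[(1R)-1-OTMP-prop-2-en-1-yl]-1,4-dioxaspiro[4.4]nonane-6-carboxylate
Product: 14 methyl (6R,7S)-7-methyl-7-[(1R)-1-OTMP-prop-2-en-1-yl]-1,4-dioxaspiro[4.4]nonane-6-carboxylate
Conditions: NaOMe (0.3 equiv), MeOH, 60 °C
Reagents that add atoms: none
Why: Methoxide-mediated epimerisation of the ester α-carbon under thermodynamic control should place the C5 ester trans to the branched C10 arm and cis to the C1 methyl, which is the trans ring-fusion relationship of the target; any reversible opening of the dioxolane from the enolate should close again under catalytic base in methanol.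

Step 12
Reactants: 14 methyl (6R,7S)-7-methyl-7-[(1R)-1-OTMP-prop-2-en-1-yl]-1,4-dioxaspiro[4.4]nonane-6-carboxylate
Product: 15 {(6S,7S)-7-methyl-7-[(1R)-1-OTMP-prop-2-en-1-yl]-1,4-dioxaspiro[4.4]nonan-6-yl}methanol
Conditions: LiAlH4, THF, 0 °C
Reagents that add atoms: none
Why: Hydride reduction of the methyl ester gives the C6 primary alcohol; alkoxyamine, ketal and alkene should be inert to LiAlH4 at 0 °C.

Step 13
Reactants: 15 {(6S,7S)-7-methyl-7-[(1R)-1-OTMP-prop-2-en-1-yl]-1,4-dioxaspiro[4.4]nonan-6-yl}methanol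
Product: 16 (6S,7S)-7-methyl-7-[(1R)-1-OTMP-prop-2-en-1-yl]-1,4-dioxaspiro[4.4]nonane-6-carbaldehyde
Conditions: Dess–Martin periodinane, pyridine, CH2Cl2, 0 °C to rt
Reagents that add atoms: none
Why: Dess–Martin oxidation gives the C6 aldehyde without base, and C5 already has the thermodynamically preferred configuration.

Step 14
Reactants: 16 (6S,7S)-7-methyl-7-[(1R)-1-OTMP-prop-2-en-1-yl]-1,4-dioxaspiro[4.4]nonane-6-carbaldehyde
Product: 17 (1S)-3-methyl-1-{(6S,7S)-7-methyl-7-[(1R)-1-OTMP-prop-2-en-1-yl]-1,4-dioxaspiro[4.4]nonan-6-yl}but-3-en-1-ol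
Conditions: (−)-Ipc2BOMe [from (+)-α-pinene], 2-methylallylmagnesium chloride, Et2O, −78 °C to rt; then 16, −78 °C to rt; NaOH, H2O2
Reagents that add atoms: 2-methylallylmagnesium chloride, C=C(C)C[Mg]Cl, transferred through B-(2-methylallyl)diisopinocampheylborane, C=C(C)CB([C@@H]1C[C@@H]2C[C@H]([C@H]1C)C2(C)C)[C@@H]1C[C@@H]2C[C@H]([C@H]1C)C2(C)C
Why: Brown asymmetric methallylboration through a chair six-membered transition state, in which the (+)-α-pinene-derived reagent should attack the Si face of the aldehyde and set (6S) under reagent control while adding C7 and C8.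

Step 15
Reactants: 17 (1S)-3-methyl-1-{(6S,7S)-7-methyl-7-[(1R)-1-OTMP-prop-2-en-1-yl]-1,4-dioxaspiro[4.4]nonan-6-yl}but-3-en-1-ol
Product: 18 (2S,3S)-2-[(1S)-1-hydroxy-3-methylbut-3-en-1-yl]-3-methyl-3-[(1R)-1-OTMP-prop-2-en-1-yl]cyclopentan-1-one
Conditions: 1 M HCl, THF, 0 °C to rt
Reagents that add atoms: water, O
Why: Acid-catalysed hydrolysis of the dioxolane frees the C4 ketone; C5 becomes enolisable again, but its configuration (side chain trans to the bulky C10 arm) is the stable one.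

Step 16
Reactants: 18 (2S,3S)-2-[(1S)-1-hydroxy-3-methylbut-3-en-1-yl]-3-methyl-3-[(1R)-1-OTMP-prop-2-en-1-yl]cyclopentan-1-one
Product: 19 (1R,2S,3S)-2-[(1S)-1-hydroxy-3-methylbut-3-en-1-yl]-3-methyl-1-(propan-2-yl)-3-[(1R)-1-OTMP-prop-2-en-1-yl]cyclopentan-1-ol
Conditions: iPrMgCl (3 equiv), LaCl3·2LiCl (1 equiv), THF, −20 to 0 °C
Reagents that add atoms: isopropylmagnesium chloride, CC(C)[Mg]Cl
Why: Lanthanide-promoted Grignard 1,2-addition to a hindered enolisable ketone, in which the nucleophile should enter anti to the adjacent C5 side chain (held on the lower face, also through its magnesium alkoxide) and so give the C4 carbinol with OH cis to C6 as in the target.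

Step 17
Reactants: 19 (1R,2S,3S)-2-[(1S)-1-hydroxy-3-methylbut-3-en-1-yl]-3-methyl-1-(propan-2-yl)-3-[(1R)-1-OTMP-prop-2-en-1-yl]cyclopentan-1-ol; 20 veratric acid
Product: 21 (1S)-1-{(1S,2R,5S)-2-hydroxy-5-methyl-2-(propan-2-yl)-5-[(1R)-1-OTMP-prop-2-en-1-yl]cyclopentyl}-3-methylbut-3-en-1-yl 3,4-dimethoxybenzoate
Conditions: EDC·HCl, DMAP, CH2Cl2, rt to 40 °C
Reagents that add atoms: none
Why: Steglich esterification should acylate the secondary C6–OH only, since the tertiary C4–OH is too hindered to react.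

Step 18
Reactants: 21 (1S)-1-{(1S,2R,5S)-2-hydroxy-5-methyl-2-(propan-2-yl)-5-[(1R)-1-OTMP-prop-2-en-1-yl]cyclopentyl}-3-methylbut-3-en-1-yl 3,4-dimethoxybenzoate
Product: 22 (1S)-1-{(1S,2R,5S)-2-hydroxy-5-[(1R)-1-hydroxyprop-2-en-1-yl]-5-methyl-2-(propan-2-yl)cyclopentyl}-3-methylbut-3-en-1-yl 3,4-dimethoxybenzoate
Conditions: Zn dust, AcOH/THF/H2O (3:1:1), 50 °C
Reagents that add atoms: none
Why: Reductive N–O cleavage of the alkoxyamine with zinc in acetic acid should release the C10 allylic alcohol without affecting the ester, the alkenes or the tertiary alcohol.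

Step 19
Reactants: 22 (1S)-1-{(1S,2R,5S)-2-hydroxy-5-[(1R)-1-hydroxyprop-2-en-1-yl]-5-methyl-2-(propan-2-yl)cyclopentyl}-3-methylbut-3-en-1-yl 3,4-dimethoxybenzoate
Product: 23 (3R,3aS,4S,8R,8aS)-3,8-dihydroxy-6,8a-dimethyl-3-(propan-2-yl)-1,2,3,3a,4,5,8,8a-octahydroazulen-4-yl 3,4-dimethoxybenzoate
Conditions: second-generation Grubbs catalyst (H2IMes)(PCy3)Cl2Ru=CHPh (10 mol %), 1,4-benzoquinone (20 mol %), toluene, 80 °C
Reagents that add atoms: none
Why: Ring-closing metathesis of the vinyl carbinol with the 1,1-disubstituted methallyl alkene should form the trisubstituted C8=C9 bond and the seven-membered ring trans-fused to the cyclopentane, the free allylic hydroxyl aiding initiation at the hindered vinyl group.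

Step 20
Reactants: 23 (3R,3aS,4S,8R,8aS)-3,8-dihydroxy-6,8a-dimethyl-3-(propan-2-yl)-1,2,3,3a,4,5,8,8a-octahydroazulen-4-yl 3,4-dimethoxybenzoate; 24 angelic acid
Product: 26 (3R,3aS,4S,8R,8aS)-3-hydroxy-6,8a-dimethyl-8-{[(2Z)-2-methylbut-2-enoyl]oxy}-3-(propan-2-yl)-1,2,3,3a,4,5,8,8a-octahydroazulen-4-yl 3,4-dimethoxybenzoate (CNP0142353.1), via mixed anhydride 25 (not isolated)
Conditions: 24, 2,4,6-trichlorobenzoyl chloride, Et3N, toluene, rt; then 23, toluene, 80 °C
Reagents that add atoms: none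
Why: Yamaguchi-type esterification through the angelic 2,4,6-trichlorobenzoic mixed anhydride should acylate the secondary allylic C10–OH at the unshielded angeloyl carbonyl without Z-to-E isomerisation, leaving the tertiary C4–OH free.

**Compound list**

1 | (S)-citronellol, (3S)-3,7-dimethyloct-6-en-1-ol | OCC[C@@H](C)CCC=C(C)C | starting material
2 | tert-butyl{[(3S)-3,7-dimethyloct-6-en-1-yl]oxy}dimethylsilane | CC(C)(C)[Si](C)(C)OCC[C@@H](C)CCC=C(C)C | intermediate
3 | secondary ozonide, tert-butyl{[(3S)-5-(5,5-dimethyl-1,2,4-trioxolan-3-yl)-3-methylpentyl]oxy}dimethylsilane | CC(C)(C)[Si](C)(C)OCC[C@@H](C)CCC1OOC(C)(C)O1 | intermediate (not isolated)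
4 | (4S)-6-[(tert-butyldimethylsilyl)oxy]-4-methylhexanal | CC(C)(C)[Si](C)(C)OCC[C@@H](C)CCC=O | intermediate
5 | methyl diazoacetate | COC(=O)C=[N+]=[N-] | starting material
6 | methyl (6S)-8-[(tert-butyldimethylsilyl)oxy]-6-methyl-3-oxooctanoate | CC(C)(C)[Si](C)(C)OCC[C@@H](C)CCC(=O)CC(=O)OC | intermediate
7 | methyl (6S)-8-[(tert-butyldimethylsilyl)oxy]-2-diazo-6-methyl-3-oxooctanoate | CC(C)(C)[Si](C)(C)OCC[C@@H](C)CCC(=O)C(=[N+]=[N-])C(=O)OC | intermediate
8 | methyl (1R,2R)-2-{2-[(tert-butyldimethylsilyl)oxy]ethyl}-2-methyl-5-oxocyclopentane-1-carboxylate | COC(=O)[C@@H]1[C@](CCO[Si](C)(C)C(C)(C)C)(C)CCC1=O | intermediate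
9 | methyl (7R)-7-{2-[(tert-butyldimethylsilyl)oxy]ethyl}-7-methyl-1,4-dioxaspiro[4.4]nonane-6-carboxylate, both epimers at target C5 | COC(=O)C1[C@](CCO[Si](C)(C)C(C)(C)C)(C)CCC12OCCO2 | intermediate
10 | methyl (7R)-7-(2-hydroxyethyl)-7-methyl-1,4-dioxaspiro[4.4]nonane-6-carboxylate, both epimers at target C5 | COC(=O)C1[C@](CCO)(C)CCC12OCCO2 | intermediate
11 | methyl (7R)-7-methyl-7-(2-oxoethyl)-1,4-dioxaspiro[4.4]nonane-6-carboxylate, both epimers at target C5 | COC(=O)C1[C@](CC=O)(C)CCC12OCCO2 | intermediate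
12 | methyl (7S)-7-methyl-7-[(1S)-2-oxo-1-OTMP-ethyl]-1,4-dioxaspiro[4.4]nonane-6-carboxylate, both epimers at target C5 | COC(=O)C1[C@]([C@H](ON3C(C)(C)CCCC3(C)C)C=O)(C)CCC12OCCO2 | intermediate
13 | methyl (7S)-7-methyl-7-[(1R)-1-OTMP-prop-2-en-1-yl]-1,4-dioxaspiro[4.4]nonane-6-carboxylate, both epimers at target C5 | COC(=O)C1[C@]([C@H](ON3C(C)(C)CCCC3(C)C)C=C)(C)CCC12OCCO2 | intermediate
14 | methyl (6R,7S)-7-methyl-7-[(1R)-1-OTMP-prop-2-en-1-yl]-1,4-dioxaspiro[4.4]nonane-6-carboxylate | COC(=O)[C@@H]1[C@]([C@H](ON3C(C)(C)CCCC3(C)C)C=C)(C)CCC12OCCO2 | intermediate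
15 | {(6S,7S)-7-methyl-7-[(1R)-1-OTMP-prop-2-en-1-yl]-1,4-dioxaspiro[4.4]nonan-6-yl}methanol | OC[C@@H]1[C@]([C@H](ON3C(C)(C)CCCC3(C)C)C=C)(C)CCC12OCCO2 | intermediate
16 | (6S,7S)-7-methyl-7-[(1R)-1-OTMP-prop-2-en-1-yl]-1,4-dioxaspiro[4.4]nonane-6-carbaldehyde | O=C[C@@H]1[C@]([C@H](ON3C(C)(C)CCCC3(C)C)C=C)(C)CCC12OCCO2 | intermediate
17 | (1S)-3-methyl-1-{(6S,7S)-7-methyl-7-[(1R)-1-OTMP-prop-2-en-1-yl]-1,4-dioxaspiro[4.4]nonan-6-yl}but-3-en-1-ol | C=C(C)C[C@H](O)[C@@H]1[C@]([C@H](ON3C(C)(C)CCCC3(C)C)C=C)(C)CCC12OCCO2 | intermediate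
18 | (2S,3S)-2-[(1S)-1-hydroxy-3-methylbut-3-en-1-yl]-3-methyl-3-[(1R)-1-OTMP-prop-2-en-1-yl]cyclopentan-1-one | C=C(C)C[C@H](O)[C@@H]1[C@]([C@H](ON2C(C)(C)CCCC2(C)C)C=C)(C)CCC1=O | intermediate
19 | (1R,2S,3S)-2-[(1S)-1-hydroxy-3-methylbut-3-en-1-yl]-3-methyl-1-(propan-2-yl)-3-[(1R)-1-OTMP-prop-2-en-1-yl]cyclopentan-1-ol | C=C(C)C[C@H](O)[C@@H]1[C@]([C@H](ON2C(C)(C)CCCC2(C)C)C=C)(C)CC[C@@]1(O)C(C)C | intermediate
20 | veratric acid, 3,4-dimethoxybenzoic acid | COc1ccc(C(=O)O)cc1OC | starting material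
21 | (1S)-1-{(1S,2R,5S)-2-hydroxy-5-methyl-2-(propan-2-yl)-5-[(1R)-1-OTMP-prop-2-en-1-yl]cyclopentyl}-3-methylbut-3-en-1-yl 3,4-dimethoxybenzoate | C=C(C)C[C@H](OC(=O)c2ccc(OC)c(OC)c2)[C@@H]1[C@]([C@H](ON3C(C)(C)CCCC3(C)C)C=C)(C)CC[C@@]1(O)C(C)C | intermediate
22 | (1S)-1-{(1S,2R,5S)-2-hydroxy-5-[(1R)-1-hydroxyprop-2-en-1-yl]-5-methyl-2-(propan-2-yl)cyclopentyl}-3-methylbut-3-en-1-yl 3,4-dimethoxybenzoate | C=C(C)C[C@H](OC(=O)c2ccc(OC)c(OC)c2)[C@@H]1[C@]([C@H](O)C=C)(C)CC[C@@]1(O)C(C)C | intermediate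
23 | (3R,3aS,4S,8R,8aS)-3,8-dihydroxy-6,8a-dimethyl-3-(propan-2-yl)-1,2,3,3a,4,5,8,8a-octahydroazulen-4-yl 3,4-dimethoxybenzoate | O[C@@H]1C=C(C)C[C@H](OC(=O)c2ccc(OC)c(OC)c2)[C@@H]2[C@]1(C)CC[C@@]2(O)C(C)C | intermediate
24 | angelic acid, (2Z)-2-methylbut-2-enoic acid | C/C=C(/C)C(=O)O | starting material
25 | (2Z)-2-methylbut-2-enoic 2,4,6-trichlorobenzoic anhydride | C/C=C(/C)C(=O)OC(=O)c1c(Cl)cc(Cl)cc1Cl | intermediate (not isolated)
26 | (3R,3aS,4S,8R,8aS)-3-hydroxy-6,8a-dimethyl-8-{[(2Z)-2-methylbut-2-enoyl]oxy}-3-(propan-2-yl)-1,2,3,3a,4,5,8,8a-octahydroazulen-4-yl 3,4-dimethoxybenzoate | C/C=C(/C)C(=O)O[C@@H]1C=C(C)C[C@H](OC(=O)c2ccc(OC)c(OC)c2)[C@@H]2[C@]1(C)CC[C@@]2(O)C(C)C | target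

**Totals.** Total step count: 20. Longest linear sequence: 20 steps from (S)-citronellol; methyl diazoacetate, veratric acid and angelic acid are used as purchased.

**Steps most likely to fail**

Step 9 (α-oxyamination). What may go wrong: slow enamine formation and oxygen transfer at C10, which is neopentylic, or poor facial selectivity if the catalyst and the adjacent C1 centre are mismatched. Fallback, from 11 back to 12: 11 is condensed with morpholine (MgSO4, CH2Cl2) to the enamine methyl (7R)-7-methyl-7-[(E)-2-(morpholin-4-yl)ethenyl]-1,4-dioxaspiro[4.4]nonane-6-carboxylate F1. F1 is oxidised with the preformed oxoammonium salt 2,2,6,6-tetramethyl-1-oxopiperidin-1-ium tetrafluoroborate (MeCN, −40 °C) and hydrolysed on aqueous work-up to 12. A stoichiometric enamine and a cationic oxygen electrophile replace the catalytic enamine and copper turnover. C10 is then set by the C1 quaternary centre alone, and the C10 epimers would be separated at 12 or 13.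

Step 14 (methallylboration). What may go wrong: sluggish addition of the bulky borane to an aldehyde flanked by two quaternary carbons, or poor facial selectivity in a mismatched pairing. Fallback, from 16 back to 17: 2-methylallylmagnesium chloride (THF, −78 °C) gives the C6-epimeric alcohols 3-methyl-1-{(6S,7S)-7-methyl-7-[(1R)-1-OTMP-prop-2-en-1-yl]-1,4-dioxaspiro[4.4]nonan-6-yl}but-3-en-1-ol F2. Dess–Martin oxidation gives the β,γ-unsaturated ketone 3-methyl-1-{(6S,7S)-7-methyl-7-[(1R)-1-OTMP-prop-2-en-1-yl]-1,4-dioxaspiro[4.4]nonan-6-yl}but-3-en-1-one F3. Corey–Bakshi–Shibata reduction with the (R)-methyl oxazaborolidine and catecholborane (toluene, −78 °C) returns 17, the face being chosen by the size difference between the C5 substituent and the methallyl CH2.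

Step 16 (isopropyl addition). What may go wrong: enolisation, reduction by β-hydride transfer from the Grignard reagent, or attack on the wrong face of the congested ketone. Fallback, from 18 back to 23: ring-closing metathesis of 18 (second-generation Grubbs catalyst, toluene, 80 °C) is carried out first and gives the bicyclic hydroxy ketone F4 (C4 ketone, C6–OH, C10–OTMP, C8=C9). 2-Propenylmagnesium bromide with CeCl3 (THF, −78 °C), a nucleophile without β-hydrogens, adds to the conformationally fixed ketone to give the isopropenyl carbinol F5. Hydrogenation with RhCl(PPh3)3 and H2 saturates only the 1,1-disubstituted alkene and gives the isopropyl carbinol F6. Steglich esterification with 20 gives the C6 veratrate F7, and zinc in acetic acid returns 23.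

**Further compounds**

F1 | step 9 | methyl (7R)-7-methyl-7-[(E)-2-(morpholin-4-yl)ethenyl]-1,4-dioxaspiro[4.4]nonane-6-carboxylate, both epimers at target C5 | COC(=O)C1[C@](/C=C/N3CCOCC3)(C)CCC12OCCO2
F2 | step 14 | 3-methyl-1-{(6S,7S)-7-methyl-7-[(1R)-1-OTMP-prop-2-en-1-yl]-1,4-dioxaspiro[4.4]nonan-6-yl}but-3-en-1-ol, both carbinol epimers | C=C(C)CC(O)[C@@H]1[C@]([C@H](ON3C(C)(C)CCCC3(C)C)C=C)(C)CCC12OCCO2
F3 | step 14 | 3-methyl-1-{(6S,7S)-7-methyl-7-[(1R)-1-OTMP-prop-2-en-1-yl]-1,4-dioxaspiro[4.4]nonan-6-yl}but-3-en-1-one | C=C(C)CC(=O)[C@@H]1[C@]([C@H](ON3C(C)(C)CCCC3(C)C)C=C)(C)CCC12OCCO2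
F4 | step 16 | bicyclic hydroxy ketone: 23 lacking the veratroyl group, with C4 as ketone and OTMP at C10 | CC1(C)CCCC(C)(C)N1O[C@@H]2C=C(C)C[C@H](O)[C@@H]3[C@]2(C)CCC3=O
F5 | step 16 | isopropenyl carbinol: F4 with 2-propenyl and OH at C4 (configuration as in 23) | CC1(C)CCCC(C)(C)N1O[C@@H]2C=C(C)C[C@H](O)[C@@H]3[C@]2(C)CC[C@@]3(O)C(C)=C
F6 | step 16 | isopropyl carbinol: 23 lacking the veratroyl group, with OTMP at C10 | CC1(C)CCCC(C)(C)N1O[C@@H]2C=C(C)C[C@H](O)[C@@H]3[C@]2(C)CC[C@@]3(O)C(C)C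
F7 | step 16 | C6 veratrate of F6: 23 with OTMP at C10 | CC1(C)CCCC(C)(C)N1O[C@@H]2C=C(C)C[C@H](OC(=O)c4ccc(OC)c(OC)c4)[C@@H]3[C@]2(C)CC[C@@]3(O)C(C)C
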